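**Plan**

- Numbering: flavanone atoms are unprimed (benzo ring A, pyranone ring C, aryl ring B); flavone atoms are double-primed (benzo ring D, pyranone ring F, aryl ring E).
- Enabling feature: C4(=O)–C3–C3''–C4''(=O) is a succinyl unit. Each carbonyl carbon carries the same phloroglucinol-type ring (A, D) and C2/C2'' carry the same 4-oxygenated aryl group. Apart from the C2''=C3'' unsaturation the skeleton is twofold symmetric, so one succinate core can acylate two identical phenols.
- Cuts, in retrosynthetic order: six O–CH3 bonds; the C2''=C3'' unsaturation (back to a twofold-symmetric 3,3''-biflavanone); O1–C2 and O1''–C2'' (to a bis(2'-hydroxychalcone)); C4–C4a and C4''–C4a'' (to a bis(arylidene)succinic acid and two phenols); the two arylidene C=C bonds (to diethyl succinate and 4-methoxybenzaldehyde). The hindered C3–C3'' bond is never formed; it comes with the succinate.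
- Forward order: the chain is built by two Stobbe condensations, rings A and D are attached in one operation, rings C and F close together by double oxa-Michael addition, ring F is dehydrogenated, and the methyl ethers are cleaved.
- Stereochemistry: C2 (S) is set by a chiral amine–thiourea catalyst in the oxa-Michael closure, and C3 (R) follows as the trans partner under thermodynamic control. The two halves of the biflavanone are equivalent, so oxidation of either leaves the required (2S,3R) flavanone.

Key step: step 4

Assumption: the sense of induction of cinchona thioureas on this α-branched bis-chalcone cannot be predicted with confidence; the quinidine-derived catalyst is written for the 2S series, and its quinine-derived pseudoenantiomer would take its place if the opposite sense is found.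

**Step 1**
Reactants: 1 diethyl succinate; 2 4-methoxybenzaldehyde
Product: 3 (E)-3-(ethoxycarbonyl)-4-(4-methoxyphenyl)but-3-enoic acid
Conditions: KOC(CH3)3, (CH3)3COH, reflux; then aq. HCl
Reagents that add atoms: none
Why: Stobbe condensation, in which the succinate enolate adds to the aldehyde and the adduct collapses by lactonisation and eliminative ring opening to a carboxylate, which makes the condensation irreversible and should give the E-arylidene half-ester with the aryl group trans to the ester.

**Step 2**
Reactants: 3 (E)-3-(ethoxycarbonyl)-4-(4-methoxyphenyl)but-3-enoic acid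
Product: 4 diethyl (E)-2-(4-methoxybenzylidene)succinate
Conditions: EtOH, cat. H2SO4, reflux
Reagents that add atoms: ethanol, CCO
Why: Fischer esterification of the unhindered CH2CO2H group restores the diester that a second enolisation requires, since the carboxylate of 3 is inert toward a further Stobbe reaction.

**Step 3**
Reactants: 4 diethyl (E)-2-(4-methoxybenzylidene)succinate; 2 4-methoxybenzaldehyde
Product: 6 (2E,3E)-2,3-bis(4-methoxybenzylidene)succinic acid, via monoethyl ester 5 (not isolated)
Conditions: KOC(CH3)3, (CH3)3COH, reflux, dark; then KOH, H2O/EtOH, reflux; aq. HCl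
Reagents that add atoms: potassium hydroxide, [K+].[OH-]
Why: A second Stobbe condensation at the remaining CH2 group installs the second arylidene carbon (the future C2'') with E geometry, and saponification of the crude half-ester in the same flask should let the symmetric E,E-diacid be purified by crystallisation.

**Step 4**
Reactants: 6 (2E,3E)-2,3-bis(4-methoxybenzylidene)succinic acid; 7 3,5-dimethoxyphenol (two molecules per molecule of 6)
Product: 9 (2E,3E)-1,4-bis(2-hydroxy-4,6-dimethoxyphenyl)-2,3-bis(4-methoxybenzylidene)butane-1,4-dione, via diaryl ester 8 (not isolated)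
Conditions: (CF3CO)2O (2.1 equiv), ClCH2CH2Cl, 0 °C to rt, dark; 7 (2.2 equiv), 0 °C to rt; then BF3·OEt2 (6 equiv), 60 °C; H2O
Reagents that add atoms: none
Why: In the first stage trifluoroacetic anhydride activates each carboxyl group of 6 toward attack by the hydroxyl of 7 to give diaryl ester 8; in the second stage BF3 promotes a Fries shift in which each acyl group moves as an acylium–aryloxyborane ion pair to the adjacent ring carbon, forming C4–C4a and C4''–C4a''. The closest known reactions are the BF3·OEt2-mediated acylation of phloroglucinol ethers by cinnamic acids to 2'-hydroxychalcones and the Fries rearrangement of aryl cinnamates. No ring is closed and no stereocentre is created, and the E geometry of both arylidene units should be carried through because neither double bond is attacked. The step needs site selectivity for the carbon ortho to the hydroxyl over the carbon between the two methoxy groups, which is secured by delivery of the acyl group from the neighbouring oxygen and by chelation of boron between the phenolic oxygen and the new ketone. It also needs acylation to win over conjugate hydroarylation of the arylidene carbons, which is secured by converting nearly all free phenol into ester before the Lewis acid is added and by the steric shielding of the α-branched, cross-conjugated diene. Intramolecular acylation onto a 4-methoxyphenyl ring is disfavoured because the position that would be attacked is meta to its methoxy group and the resulting ring could not aromatise.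

**Step 5**
Reactants: 9 (2E,3E)-1,4-bis(2-hydroxy-4,6-dimethoxyphenyl)-2,3-bis(4-methoxybenzylidene)butane-1,4-dione
Product: 10 (2S,3R,2''S,3''R)-5,7,5'',7''-tetramethoxy-2,2''-bis(4-methoxyphenyl)-3,3''-bichromane-4,4''-dione (trans,trans, twofold symmetric)
Conditions: 1-[3,5-bis(trifluoromethyl)phenyl]-3-(9-deoxy-9-epi-quinidin-9-yl)thiourea (20 mol%), toluene, 25 °C, dark; crystallisation
Reagents that add atoms: none
Why: Enantioselective intramolecular oxa-Michael addition (6-endo closure of a 2'-hydroxychalcone) under bifunctional amine–thiourea catalysis, in which the quinuclidine deprotonates the phenol while the thiourea binds the enone carbonyl so that each phenoxide adds to one face of its arylidene carbon and sets C2 and C2'' as S, after which C3 and C3'' settle by enolisation into the trans (R) arrangement with both substituents equatorial; because one molecule requires two catalyst-controlled additions, the minor sense of addition should end up mainly in the separable meso diastereomer, which raises the enantiomeric purity of the twofold-symmetric product.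

**Step 6**
Reactants: 10 (2S,3R,2''S,3''R)-5,7,5'',7''-tetramethoxy-2,2''-bis(4-methoxyphenyl)-3,3''-bichromane-4,4''-dione
Product: 11 (2S,3R)-5,7-dimethoxy-3-[5,7-dimethoxy-2-(4-methoxyphenyl)-4-oxo-4H-chromen-3-yl]-2-(4-methoxyphenyl)chroman-4-one
Conditions: DDQ (1.0 equiv), 1,4-dioxane, 100 °C; recovered 10 recycled
Reagents that add atoms: none
Why: Dehydrogenation of a flavanone to a flavone by 2,3-dichloro-5,6-dicyano-1,4-benzoquinone, in which hydride is removed from C2 (benzylic to the 4-methoxyphenyl ring and α to the ring oxygen) and the C3 proton is then lost; the untouched half keeps C2 unaffected and C3 in its preferred trans arrangement, the twofold axis of 10 makes oxidation of either half give the same product, and one equivalent of oxidant with recycling of unreacted 10 should limit oxidation of the second ring.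

**Step 7**
Reactants: 11 (2S,3R)-5,7-dimethoxy-3-[5,7-dimethoxy-2-(4-methoxyphenyl)-4-oxo-4H-chromen-3-yl]-2-(4-methoxyphenyl)chroman-4-one
Product: 12 (2S,3R)-5,7-dihydroxy-3-[5,7-dihydroxy-2-(4-hydroxyphenyl)-4-oxo-4H-chromen-3-yl]-2-(4-hydroxyphenyl)chroman-4-one (CNP0208264.1)
Conditions: BBr3 (12 equiv), CH2Cl2, −78 °C to rt; H2O
Reagents that add atoms: none
Why: Lewis-acid cleavage of aryl methyl ethers by BBr3 (bromide attack on the methyl group of each aryloxonium–borane complex) should free all six phenols, the methoxy groups peri to the carbonyls reacting first through chelation, while the flavanone centres are preserved because no base is present and the trans-diequatorial arrangement at C2/C3 is the thermodynamic one.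

**Compound list**

1 | diethyl succinate | CCOC(=O)CCC(=O)OCC | starting material
2 | 4-methoxybenzaldehyde | COc1ccc(C=O)cc1 | starting material
3 | (E)-3-(ethoxycarbonyl)-4-(4-methoxyphenyl)but-3-enoic acid | COc1ccc(/C=C(\CC(=O)O)C(=O)OCC)cc1 | intermediate
4 | diethyl (E)-2-(4-methoxybenzylidene)succinate | COc1ccc(/C=C(\CC(=O)OCC)C(=O)OCC)cc1 | intermediate
5 | monoethyl (2E,3E)-2,3-bis(4-methoxybenzylidene)succinate (formed in the flask, not isolated) | CCOC(=O)C(=C/c1ccc(OC)cc1)/C(=C\c1ccc(OC)cc1)C(=O)O | intermediate
6 | (2E,3E)-2,3-bis(4-methoxybenzylidene)succinic acid | OC(=O)C(=C/c1ccc(OC)cc1)/C(=C\c1ccc(OC)cc1)C(=O)O | intermediate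
7 | 3,5-dimethoxyphenol | COc1cc(O)cc(OC)c1 | starting material
8 | bis(3,5-dimethoxyphenyl) (2E,3E)-2,3-bis(4-methoxybenzylidene)succinate (formed in the flask, not isolated) | COc1cc(OC)cc(c1)OC(=O)C(=C/c1ccc(OC)cc1)/C(=C\c1ccc(OC)cc1)C(=O)Oc1cc(OC)cc(OC)c1 | intermediate
9 | (2E,3E)-1,4-bis(2-hydroxy-4,6-dimethoxyphenyl)-2,3-bis(4-methoxybenzylidene)butane-1,4-dione | O=C(c1c(O)cc(OC)cc1OC)C(=C/c1ccc(OC)cc1)/C(=C\c1ccc(OC)cc1)C(=O)c1c(O)cc(OC)cc1OC | intermediate
10 | (2S,3R,2''S,3''R)-5,7,5'',7''-tetramethoxy-2,2''-bis(4-methoxyphenyl)-3,3''-bichromane-4,4''-dione | O=C1c2c(OC)cc(OC)cc2O[C@H](c2ccc(OC)cc2)[C@H]1[C@H]3C(=O)c4c(OC)cc(OC)cc4O[C@@H]3c5ccc(OC)cc5 | intermediate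
11 | (2S,3R)-5,7-dimethoxy-3-[5,7-dimethoxy-2-(4-methoxyphenyl)-4-oxo-4H-chromen-3-yl]-2-(4-methoxyphenyl)chroman-4-one | O=C1c2c(OC)cc(OC)cc2O[C@H](c2ccc(OC)cc2)[C@H]1c1c(-c2ccc(OC)cc2)oc2cc(OC)cc(OC)c2c1=O | intermediate
12 | (2S,3R)-5,7-dihydroxy-3-[5,7-dihydroxy-2-(4-hydroxyphenyl)-4-oxo-4H-chromen-3-yl]-2-(4-hydroxyphenyl)chroman-4-one | O=C1c2c(O)cc(O)cc2O[C@H](c2ccc(O)cc2)[C@H]1c1c(-c2ccc(O)cc2)oc2cc(O)cc(O)c2c1=O | target

Total step count: 7
Longest linear sequence: 7 steps (1 → 3 → 4 → 6 → 9 → 10 → 11 → 12)

**Steps most likely to fail**

Step 5. The two C–O bond formations may not be under sufficient catalyst control. Closure of the α-branched enones may be slow or reversible, and the second closure may be mismatched with the centres already present, which would erode enantiomeric purity and divert material into the meso series. The fallback takes the stereochemistry from resolution instead of catalysis. It sets out from 9: closure with CH3CO2Na in refluxing ethanol (thermodynamic oxa-Michael addition) would give the trans,trans biflavanones without a chiral reagent, namely 10 together with its mirror image, the (2R,3S,2''R,3''S)-biflavanone hexamethyl ether F1, and the meso (2S,3R,2''R,3''S)-biflavanone hexamethyl ether F2. The racemate is separated from the meso compound by crystallisation or chromatography and resolved by preparative chromatography on a polysaccharide chiral stationary phase, which returns the route at 10. The unwanted isomers can be re-equilibrated with the same base through ring opening and resolved again.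

Step 6. The dehydrogenation may not stop after one ring, or hydride abstraction at the hindered trans-2,3-disubstituted pyranone may be too slow at a temperature the remaining flavanone tolerates. The fallback replaces direct dehydrogenation by enol-silane chemistry with stoichiometric control. It sets out from 10: soft enolisation of one ketone with (CH3)3SiOSO2CF3 (one equivalent) and Et3N in CH2Cl2 at 0 °C would give the mono(trimethylsilyl enol ether) of 10 F3. Saegusa–Ito oxidation with Pd(OAc)2 in CH3CN (divalent palladium enolate, then β-hydride elimination of the C2 hydrogen to the conjugated chromone) returns the route at 11.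

Step 4. The acyl shift from oxygen to carbon may be incomplete or may go to the carbon between the two methoxy groups, and residual free phenol may add through its ring to an arylidene carbon and lactonise. The fallback removes both the free hydroxyl and the regiochemical choice from the arene. It sets out from 6: Friedel–Crafts acylation of 1,3,5-trimethoxybenzene (two equivalents), which has a single kind of ring position, with (CF3CO)2O and catalytic H3PO4 in CH2Cl2 would give (2E,3E)-2,3-bis(4-methoxybenzylidene)-1,4-bis(2,4,6-trimethoxyphenyl)butane-1,4-dione F4. Chelation-controlled cleavage of one methoxy group ortho to each carbonyl with BCl3 in CH2Cl2 (−78 to 0 °C) returns the route at 9.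

**Further compounds**

F1 | step 5 | (2R,3S,2''R,3''S)-5,7,5'',7''-tetramethoxy-2,2''-bis(4-methoxyphenyl)-3,3''-bichromane-4,4''-dione (mirror image of 10) | O=C1c2c(OC)cc(OC)cc2O[C@@H](c2ccc(OC)cc2)[C@@H]1[C@@H]3C(=O)c4c(OC)cc(OC)cc4O[C@H]3c5ccc(OC)cc5
F2 | step 5 | meso-(2S,3R,2''R,3''S)-5,7,5'',7''-tetramethoxy-2,2''-bis(4-methoxyphenyl)-3,3''-bichromane-4,4''-dione | O=C1c2c(OC)cc(OC)cc2O[C@H](c2ccc(OC)cc2)[C@H]1[C@@H]3C(=O)c4c(OC)cc(OC)cc4O[C@H]3c5ccc(OC)cc5
F3 | step 6 | mono(trimethylsilyl enol ether) of 10 (one half C3=C4–OSi(CH3)3, remaining stereocentres as in 10) | COc1cc(OC)c2c(c1)O[C@H](c1ccc(OC)cc1)C(=C2O[Si](C)(C)C)[C@H]1C(=O)c3c(OC)cc(OC)cc3O[C@@H]1c1ccc(OC)cc1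
F4 | step 4 | (2E,3E)-2,3-bis(4-methoxybenzylidene)-1,4-bis(2,4,6-trimethoxyphenyl)butane-1,4-dione | O=C(c1c(OC)cc(OC)cc1OC)C(=C/c1ccc(OC)cc1)/C(=C\c1ccc(OC)cc1)C(=O)c1c(OC)cc(OC)cc1OC
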